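**Plan**

Ring A (C1 CH2OH, C2 bridging CH2, C3 OH, C4 OMe, C5 OH, C6 H) carries the O,O,O,H run C3–C6, a 2‑methoxyacetoacetate in disguise; C1 and C2 are then an alkyne.
Retrosynthesis: the bridging CH2 goes back to a ketone, ring A is cut at C6–C1 and C2–C3 into an oxygenated diene and an aroylalkyne, and the ynone is cut at the carbonyl–alkyne bond into the ring B aldehyde and a propargyl ether.
Forward: the diene arm (from methyl acetoacetate) and the ynone arm (ring B carried intact from vanillin, plus propargyl alcohol) are made separately; ring A is then formed in one Diels–Alder benzannulation.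
The diaryl ketone is reduced to CH2 through an o‑quinone methide and the silyl ethers are removed.
The target has no stereocentre; the only selectivity to control is the regiochemistry of the cycloaddition.

Key step: step 12

Assumptions: the target is achiral, so the compound as drawn is the single species required. The E/Z geometry shown for 4, 5, 6 and 21 is the expected one but has no consequence, because these carbons end in aromatic ring A or the CH2 bridge. The diene is made with a TBS group on O‑3 and a TMS group on O‑1, so that the key step delivers ring A with OH (C3), OMe (C4) and OTBS (C5) already differentiated. TBS = tert‑butyldimethylsilyl, TMS = trimethylsilyl, p‑ABSA = 4‑acetamidobenzenesulfonyl azide.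

**Diene arm**

Step 1
Reactants: 1 methyl acetoacetate
Product: 2 methyl 2‑diazo‑3‑oxobutanoate
Conditions: p‑ABSA, Et3N, MeCN, 0 °C → rt
Reagents that add atoms: 4‑acetamidobenzenesulfonyl azide, CC(=O)Nc1ccc(cc1)S(=O)(=O)N=[N+]=[N-]
Why: Regitz diazo transfer to the doubly activated methylene of a β‑keto ester is a standard, reliable reaction.

Step 2
Reactants: 2 methyl 2‑diazo‑3‑oxobutanoate
Product: 3 methyl 2‑methoxy‑3‑oxobutanoate (racemic)
Conditions: Rh2(OAc)4 (1 mol%), MeOH, CH2Cl2, reflux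
Reagents that add atoms: methanol, CO
Why: Rhodium(II) carbenoid O–H insertion into an alcohol is well established for 2‑diazo‑1,3‑dicarbonyl compounds and installs the future C4 methoxy group without strong base.

Step 3
Reactants: 3 methyl 2‑methoxy‑3‑oxobutanoate
Product: 4 methyl (2Z)‑3‑(tert‑butyldimethylsilyloxy)‑2‑methoxybut‑2‑enoate
Conditions: TBSOTf, Et3N, CH2Cl2, 0 °C
Reagents that add atoms: tert‑butyldimethylsilyl triflate, CC(C)(C)[Si](C)(C)OS(=O)(=O)C(F)(F)F
Why: Soft enolisation of the β‑keto ester with a silyl triflate and triethylamine removes the most acidic C2–H and should give the conjugated silyl enol ether, the robust TBS group keeping this oxygen (future C5–O) protected after the key step.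

Step 4
Reactants: 4 methyl (2Z)‑3‑(tert‑butyldimethylsilyloxy)‑2‑methoxybut‑2‑enoate
Product: 6 (1E)‑3‑(tert‑butyldimethylsilyloxy)‑1,2‑dimethoxy‑1‑(trimethylsilyloxy)buta‑1,3‑diene, via lithium dienolate 5 (not isolated)
Conditions: LDA, THF, −78 °C; then TMSCl, −78 → 0 °C; used crude after filtration under argon
Reagents that add atoms: chlorotrimethylsilane, C[Si](C)(C)Cl
Why: γ‑Deprotonation of a 3‑silyloxy‑2‑enoate with LDA and O‑silylation of the dienolate is the standard route to 1‑alkoxy‑1,3‑bis(silyloxy)buta‑1,3‑dienes, and the labile TMS ketene acetal marks the oxygen (future C3–OH) to be freed on work‑up.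

**Ynone arm**

Step 5
Reactants: 7 vanillin
Product: 8 5‑bromovanillin (3‑bromo‑4‑hydroxy‑5‑methoxybenzaldehyde)
Conditions: Br2, MeOH, 0 °C → rt
Reagents that add atoms: bromine, BrBr
Why: Electrophilic aromatic bromination of vanillin goes ortho to the free phenol, the para position being blocked by the formyl group.

Step 6
Reactants: 8 5‑bromovanillin
Product: 9 2,3‑dibromo‑4‑hydroxy‑5‑methoxybenzaldehyde (5,6‑dibromovanillin)
Conditions: Br2, Fe powder (cat.), AcOH, rt
Reagents that add atoms: bromine, BrBr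
Why: A second iron‑catalysed electrophilic bromination should enter the remaining activated position para to the methoxy group, the site between CHO and OMe being hindered, which gives the contiguous dibromide of ring B.

Step 7
Reactants: 9 2,3‑dibromo‑4‑hydroxy‑5‑methoxybenzaldehyde
Product: 10 2,3‑dibromo‑4,5‑dihydroxybenzaldehyde
Conditions: AlCl3, pyridine, CH2Cl2, reflux; then aq. HCl
Reagents that add atoms: none
Why: Aluminium chloride–pyridine demethylation is selective for a methyl ether next to a free phenol, since the aluminium phenoxide chelates the methoxy oxygen and pyridine takes the methyl group, and it leaves aldehyde and aryl bromides untouched.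

Step 8
Reactants: 10 2,3‑dibromo‑4,5‑dihydroxybenzaldehyde
Product: 11 2,3‑dibromo‑4,5‑bis(tert‑butyldimethylsilyloxy)benzaldehyde
Conditions: TBSCl, imidazole, DMF, rt
Reagents that add atoms: tert‑butyldimethylsilyl chloride, CC(C)(C)[Si](C)(C)Cl
Why: Standard silylation masks the acidic catechol for the organolithium step with groups that fluoride removes at the end without touching the aryl bromides or the methyl ether.

Step 9
Reactants: 12 propargyl alcohol
Product: 13 tert‑butyldimethyl(prop‑2‑yn‑1‑yloxy)silane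
Conditions: TBSCl, imidazole, CH2Cl2, 0 °C → rt
Reagents that add atoms: tert‑butyldimethylsilyl chloride, CC(C)(C)[Si](C)(C)Cl
Why: Standard silylation of a primary alcohol, so that only the alkyne C–H is deprotonated in the next step.

Step 10
Reactants: 13 tert‑butyldimethyl(prop‑2‑yn‑1‑yloxy)silane; 11 2,3‑dibromo‑4,5‑bis(tert‑butyldimethylsilyloxy)benzaldehyde
Product: 15 4‑(tert‑butyldimethylsilyloxy)‑1‑[2,3‑dibromo‑4,5‑bis(tert‑butyldimethylsilyloxy)phenyl]but‑2‑yn‑1‑ol (racemic), via lithium acetylide 14 (not isolated)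
Conditions: 13, n‑BuLi, THF, −78 °C; then 11, −78 → −20 °C; aq. NH4Cl
Reagents that add atoms: none
Why: 1,2‑Addition of a lithium acetylide to an aromatic aldehyde is fast at −78 °C, and with all butyllithium consumed by the alkyne beforehand no bromine–lithium exchange should occur.

Step 11
Reactants: 15 4‑(tert‑butyldimethylsilyloxy)‑1‑[2,3‑dibromo‑4,5‑bis(tert‑butyldimethylsilyloxy)phenyl]but‑2‑yn‑1‑ol
Product: 16 4‑(tert‑butyldimethylsilyloxy)‑1‑[2,3‑dibromo‑4,5‑bis(tert‑butyldimethylsilyloxy)phenyl]but‑2‑yn‑1‑one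
Conditions: activated MnO2, CH2Cl2, rt
Reagents that add atoms: none
Why: Manganese dioxide oxidation of benzylic–propargylic alcohols to ynones proceeds under neutral conditions that spare all silyl ethers.

**Ring A and endgame**

Step 12
Reactants: 6 (1E)‑3‑(tert‑butyldimethylsilyloxy)‑1,2‑dimethoxy‑1‑(trimethylsilyloxy)buta‑1,3‑diene; 16 4‑(tert‑butyldimethylsilyloxy)‑1‑[2,3‑dibromo‑4,5‑bis(tert‑butyldimethylsilyloxy)phenyl]but‑2‑yn‑1‑one
Product: 19 [2,3‑dibromo‑4,5‑bis(tert‑butyldimethylsilyloxy)phenyl][4‑(tert‑butyldimethylsilyloxy)‑6‑[(tert‑butyldimethylsilyloxy)methyl]‑2‑hydroxy‑3‑methoxyphenyl]methanone, via cyclohexa‑1,4‑diene cycloadduct 17 (not isolated), via aryl trimethylsilyl ether 18 (not isolated)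
Conditions: 6 (2 equiv), toluene, 80 °C; then 10% aq. citric acid, THF, 0 °C
Reagents that add atoms: none
Why: The electron‑rich dioxygenated diene should add thermally across the ynone triple bond in a normal‑electron‑demand Diels–Alder reaction, the closest known reaction being the cycloaddition of 1‑alkoxy‑1,3‑bis(silyloxy)buta‑1,3‑dienes with acetylenic ketones and esters to give resorcinols and salicylates. Ring A is closed by the intermolecular [4+2] itself, which forms C6–C1 and C2–C3 in a concerted but asynchronous way; a stepwise Mukaiyama–Michael addition followed by 6‑exo‑trig closure of the allenyl silyl ether carbon onto the ester‑derived oxocarbenium carbon would give the same ring. Regiochemistry is the selectivity needed: the CH2 terminus, the most nucleophilic diene carbon, bonds to the ynone β‑carbon bearing CH2OTBS and the ketene acetal carbon bonds to the α‑carbon, which places the aroyl group next to the future C3 hydroxyl. Cycloadduct 17 has OMe on its ketal carbon and H on C6, so 1,4‑elimination of methanol aromatises it to 18. The citric acid work‑up should cleave only the labile aryl O–SiMe3 bond ortho to the carbonyl, so ring A emerges with OH at C3, OMe at C4 and OTBS at C5; no stereocentre remains, the ketal stereocentre of 17 being lost on aromatisation.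

Step 13
Reactants: 19 [2,3‑dibromo‑4,5‑bis(tert‑butyldimethylsilyloxy)phenyl][4‑(tert‑butyldimethylsilyloxy)‑6‑[(tert‑butyldimethylsilyloxy)methyl]‑2‑hydroxy‑3‑methoxyphenyl]methanone
Product: 22 2‑[2,3‑dibromo‑4,5‑bis(tert‑butyldimethylsilyloxy)benzyl]‑5‑(tert‑butyldimethylsilyloxy)‑3‑[(tert‑butyldimethylsilyloxy)methyl]‑6‑methoxyphenol, via aryl ethyl carbonate 20 (not isolated), via o‑quinone methide 21 (not isolated)
Conditions: ClCO2Et, Et3N, THF, 0 °C; then NaBH4, H2O, 0 °C → rt
Reagents that add atoms: none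
Why: This is the known reductive deoxygenation of o‑acylphenols through their ethyl carbonates: borohydride reduces the ketone, the carbonate migrates to the benzylic alkoxide and is expelled by the phenoxide to give o‑quinone methide 21, which takes up a second hydride, all under basic conditions that should leave the CH2OTBS group, the aryl bromides and the silyl ethers alone.

Step 14
Reactants: 22 2‑[2,3‑dibromo‑4,5‑bis(tert‑butyldimethylsilyloxy)benzyl]‑5‑(tert‑butyldimethylsilyloxy)‑3‑[(tert‑butyldimethylsilyloxy)methyl]‑6‑methoxyphenol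
Product: 23 3,4‑dibromo‑5‑{[2,4‑dihydroxy‑6‑(hydroxymethyl)‑3‑methoxyphenyl]methyl}benzene‑1,2‑diol (target)
Conditions: TBAF, AcOH, THF, 0 °C → rt, under argon
Reagents that add atoms: none
Why: Fluoride cleavage of the three aryl and one primary alkyl TBS ethers, buffered with acetic acid so that air‑sensitive polyphenoxides are not generated, should release the target, whose methyl ether, bromides and benzylic alcohol are inert to these conditions.

**Compound list**

1 | methyl acetoacetate | COC(=O)CC(C)=O | starting material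
2 | methyl 2‑diazo‑3‑oxobutanoate | COC(=O)C(=[N+]=[N-])C(C)=O | intermediate
3 | methyl 2‑methoxy‑3‑oxobutanoate (racemic) | COC(=O)C(OC)C(C)=O | intermediate
4 | methyl (2Z)‑3‑(tert‑butyldimethylsilyloxy)‑2‑methoxybut‑2‑enoate | C/C(O[Si](C)(C)C(C)(C)C)=C(/OC)C(=O)OC | intermediate
5 | lithium (1Z)‑3‑(tert‑butyldimethylsilyloxy)‑1,2‑dimethoxybuta‑1,3‑dien‑1‑olate (not isolated) | C=C(O[Si](C)(C)C(C)(C)C)/C(OC)=C(/OC)O[Li] | intermediate
6 | (1E)‑3‑(tert‑butyldimethylsilyloxy)‑1,2‑dimethoxy‑1‑(trimethylsilyloxy)buta‑1,3‑diene | C=C(O[Si](C)(C)C(C)(C)C)/C(OC)=C(/OC)O[Si](C)(C)C | intermediate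
7 | vanillin | COc1cc(C=O)ccc1O | starting material
8 | 5‑bromovanillin | COc1cc(C=O)cc(Br)c1O | intermediate
9 | 2,3‑dibromo‑4‑hydroxy‑5‑methoxybenzaldehyde | COc1cc(C=O)c(Br)c(Br)c1O | intermediate
10 | 2,3‑dibromo‑4,5‑dihydroxybenzaldehyde | O=Cc1cc(O)c(O)c(Br)c1Br | intermediate
11 | 2,3‑dibromo‑4,5‑bis(tert‑butyldimethylsilyloxy)benzaldehyde | O=Cc1cc(O[Si](C)(C)C(C)(C)C)c(O[Si](C)(C)C(C)(C)C)c(Br)c1Br | intermediate
12 | propargyl alcohol | C#CCO | starting material
13 | tert‑butyldimethyl(prop‑2‑yn‑1‑yloxy)silane | C#CCO[Si](C)(C)C(C)(C)C | intermediate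
14 | [3‑(tert‑butyldimethylsilyloxy)prop‑1‑yn‑1‑yl]lithium (not isolated) | [Li]C#CCO[Si](C)(C)C(C)(C)C | intermediate
15 | 4‑(tert‑butyldimethylsilyloxy)‑1‑[2,3‑dibromo‑4,5‑bis(tert‑butyldimethylsilyloxy)phenyl]but‑2‑yn‑1‑ol (racemic) | OC(C#CCO[Si](C)(C)C(C)(C)C)c1cc(O[Si](C)(C)C(C)(C)C)c(O[Si](C)(C)C(C)(C)C)c(Br)c1Br | intermediate
16 | 4‑(tert‑butyldimethylsilyloxy)‑1‑[2,3‑dibromo‑4,5‑bis(tert‑butyldimethylsilyloxy)phenyl]but‑2‑yn‑1‑one | O=C(C#CCO[Si](C)(C)C(C)(C)C)c1cc(O[Si](C)(C)C(C)(C)C)c(O[Si](C)(C)C(C)(C)C)c(Br)c1Br | intermediate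
17 | [4‑(tert‑butyldimethylsilyloxy)‑2‑[(tert‑butyldimethylsilyloxy)methyl]‑5,6‑dimethoxy‑6‑(trimethylsilyloxy)cyclohexa‑1,4‑dien‑1‑yl][2,3‑dibromo‑4,5‑bis(tert‑butyldimethylsilyloxy)phenyl]methanone (racemic, not isolated) | COC1(O[Si](C)(C)C)C(OC)=C(O[Si](C)(C)C(C)(C)C)CC(CO[Si](C)(C)C(C)(C)C)=C1C(=O)c1cc(O[Si](C)(C)C(C)(C)C)c(O[Si](C)(C)C(C)(C)C)c(Br)c1Br | intermediate
18 | [2,3‑dibromo‑4,5‑bis(tert‑butyldimethylsilyloxy)phenyl][4‑(tert‑butyldimethylsilyloxy)‑6‑[(tert‑butyldimethylsilyloxy)methyl]‑3‑methoxy‑2‑(trimethylsilyloxy)phenyl]methanone (not isolated) | COc1c(O[Si](C)(C)C(C)(C)C)cc(CO[Si](C)(C)C(C)(C)C)c(C(=O)c2cc(O[Si](C)(C)C(C)(C)C)c(O[Si](C)(C)C(C)(C)C)c(Br)c2Br)c1O[Si](C)(C)C | intermediate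
19 | [2,3‑dibromo‑4,5‑bis(tert‑butyldimethylsilyloxy)phenyl][4‑(tert‑butyldimethylsilyloxy)‑6‑[(tert‑butyldimethylsilyloxy)methyl]‑2‑hydroxy‑3‑methoxyphenyl]methanone | COc1c(O[Si](C)(C)C(C)(C)C)cc(CO[Si](C)(C)C(C)(C)C)c(C(=O)c2cc(O[Si](C)(C)C(C)(C)C)c(O[Si](C)(C)C(C)(C)C)c(Br)c2Br)c1O | intermediate
20 | 2‑[2,3‑dibromo‑4,5‑bis(tert‑butyldimethylsilyloxy)benzoyl]‑5‑(tert‑butyldimethylsilyloxy)‑3‑[(tert‑butyldimethylsilyloxy)methyl]‑6‑methoxyphenyl ethyl carbonate (not isolated) | CCOC(=O)Oc1c(OC)c(O[Si](C)(C)C(C)(C)C)cc(CO[Si](C)(C)C(C)(C)C)c1C(=O)c1cc(O[Si](C)(C)C(C)(C)C)c(O[Si](C)(C)C(C)(C)C)c(Br)c1Br | intermediate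
21 | (6Z)‑6‑{[2,3‑dibromo‑4,5‑bis(tert‑butyldimethylsilyloxy)phenyl]methylidene}‑3‑(tert‑butyldimethylsilyloxy)‑5‑[(tert‑butyldimethylsilyloxy)methyl]‑2‑methoxycyclohexa‑2,4‑dien‑1‑one (o‑quinone methide, not isolated) | COC1=C(O[Si](C)(C)C(C)(C)C)C=C(CO[Si](C)(C)C(C)(C)C)/C(=C/c2cc(O[Si](C)(C)C(C)(C)C)c(O[Si](C)(C)C(C)(C)C)c(Br)c2Br)C1=O | intermediate
22 | 2‑[2,3‑dibromo‑4,5‑bis(tert‑butyldimethylsilyloxy)benzyl]‑5‑(tert‑butyldimethylsilyloxy)‑3‑[(tert‑butyldimethylsilyloxy)methyl]‑6‑methoxyphenol | COc1c(O[Si](C)(C)C(C)(C)C)cc(CO[Si](C)(C)C(C)(C)C)c(Cc2cc(O[Si](C)(C)C(C)(C)C)c(O[Si](C)(C)C(C)(C)C)c(Br)c2Br)c1O | intermediate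
23 | 3,4‑dibromo‑5‑{[2,4‑dihydroxy‑6‑(hydroxymethyl)‑3‑methoxyphenyl]methyl}benzene‑1,2‑diol | COc1c(O)cc(CO)c(Cc2cc(O)c(O)c(Br)c2Br)c1O | target

**Step count and risks**

Total steps: 14. Longest linear sequence: 9 steps (5, 6, 7, 8, 10, 11, 12, 13, 14, from vanillin).

Step 12. The internal, ortho‑hindered ynone may react sluggishly, so that hydrolysis or oligomerisation of the diene, or attack at the carbonyl, outruns the cycloaddition. Fallback: leave the route at 10 and join the rings by Friedel–Crafts benzylation instead. Reduction of 10 with NaBH4 in THF–water should give 2,3‑dibromo‑4,5‑dihydroxybenzyl alcohol F1. Under BF3·OEt2 in dioxane its p‑hydroxybenzyl cation should alkylate an excess of commercial methyl 3,5‑dihydroxy‑4‑methoxybenzoate at the one symmetry‑unique position ortho and para to the two hydroxyls, giving methyl 2‑(2,3‑dibromo‑4,5‑dihydroxybenzyl)‑3,5‑dihydroxy‑4‑methoxybenzoate F2. Reduction of the ester with excess DIBAL‑H in THF returns to the route at target 23.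

Step 13. Hydride delivery to the tri‑ortho‑substituted ketone may be slow, and loss of the carbonate before reduction would return the chelated, unreactive hydroxy ketone. Fallback: from 19, reduce the ketone with DIBAL‑H in CH2Cl2 at −78 °C to the diaryl carbinol [2,3‑dibromo‑4,5‑bis(tert‑butyldimethylsilyloxy)phenyl][4‑(tert‑butyldimethylsilyloxy)‑6‑[(tert‑butyldimethylsilyloxy)methyl]‑2‑hydroxy‑3‑methoxyphenyl]methanol F3. Ionic hydrogenation with Et3SiH and TFA in CH2Cl2 at −40 °C should ionise the doubly benzylic, o‑hydroxy‑stabilised position ahead of the primary benzylic silyl ether and rejoin the route at 22.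

Step 4. γ‑Deprotonation of the hindered TBS enol ether may be incomplete or accompanied by C‑silylation, and the ketene acetal may hydrolyse during isolation. Fallback: from 3, double soft enolisation with TMSOTf (2.2 equiv) and Et3N in Et2O at 0 °C gives (1E)‑1,2‑dimethoxy‑1,3‑bis(trimethylsilyloxy)buta‑1,3‑diene F4 in one operation without a lithium enolate. Heated with 16 as in step 12 it should give cycloadduct F5, which loses methanol to the bis(trimethylsilyl) ether F6; neither is isolated, and the acidic work‑up gives [2,3‑dibromo‑4,5‑bis(tert‑butyldimethylsilyloxy)phenyl][6‑[(tert‑butyldimethylsilyloxy)methyl]‑2,4‑dihydroxy‑3‑methoxyphenyl]methanone F7. TBSCl (1 equiv) and imidazole in DMF should silylate only the 4‑hydroxyl, the 2‑hydroxyl being hydrogen‑bonded to the ketone and flanked on both sides, which rejoins the route at 19.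

**Further compounds**

F1 | step 12 | 2,3‑dibromo‑4,5‑dihydroxybenzyl alcohol | OCc1cc(O)c(O)c(Br)c1Br
F2 | step 12 | methyl 2‑(2,3‑dibromo‑4,5‑dihydroxybenzyl)‑3,5‑dihydroxy‑4‑methoxybenzoate | COC(=O)c1cc(O)c(OC)c(O)c1Cc1cc(O)c(O)c(Br)c1Br
F3 | step 13 | [2,3‑dibromo‑4,5‑bis(tert‑butyldimethylsilyloxy)phenyl][4‑(tert‑butyldimethylsilyloxy)‑6‑[(tert‑butyldimethylsilyloxy)methyl]‑2‑hydroxy‑3‑methoxyphenyl]methanol (racemic) | COc1c(O[Si](C)(C)C(C)(C)C)cc(CO[Si](C)(C)C(C)(C)C)c(C(O)c2cc(O[Si](C)(C)C(C)(C)C)c(O[Si](C)(C)C(C)(C)C)c(Br)c2Br)c1O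
F4 | step 4 | (1E)‑1,2‑dimethoxy‑1,3‑bis(trimethylsilyloxy)buta‑1,3‑diene | C=C(O[Si](C)(C)C)/C(OC)=C(/OC)O[Si](C)(C)C
F5 | step 4 | [2‑[(tert‑butyldimethylsilyloxy)methyl]‑5,6‑dimethoxy‑4,6‑bis(trimethylsilyloxy)cyclohexa‑1,4‑dien‑1‑yl][2,3‑dibromo‑4,5‑bis(tert‑butyldimethylsilyloxy)phenyl]methanone (racemic, not isolated) | COC1(O[Si](C)(C)C)C(OC)=C(O[Si](C)(C)C)CC(CO[Si](C)(C)C(C)(C)C)=C1C(=O)c1cc(O[Si](C)(C)C(C)(C)C)c(O[Si](C)(C)C(C)(C)C)c(Br)c1Br
F6 | step 4 | [2,3‑dibromo‑4,5‑bis(tert‑butyldimethylsilyloxy)phenyl][6‑[(tert‑butyldimethylsilyloxy)methyl]‑3‑methoxy‑2,4‑bis(trimethylsilyloxy)phenyl]methanone (not isolated) | COc1c(O[Si](C)(C)C)cc(CO[Si](C)(C)C(C)(C)C)c(C(=O)c2cc(O[Si](C)(C)C(C)(C)C)c(O[Si](C)(C)C(C)(C)C)c(Br)c2Br)c1O[Si](C)(C)C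
F7 | step 4 | [2,3‑dibromo‑4,5‑bis(tert‑butyldimethylsilyloxy)phenyl][6‑[(tert‑butyldimethylsilyloxy)methyl]‑2,4‑dihydroxy‑3‑methoxyphenyl]methanone | COc1c(O)cc(CO[Si](C)(C)C(C)(C)C)c(C(=O)c2cc(O[Si](C)(C)C(C)(C)C)c(O[Si](C)(C)C(C)(C)C)c(Br)c2Br)c1O
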